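**Retrosynthetic overview**

1. Locants used for the target: C1 (CH–OAc), C2 (CH2), C3 (C(OH)iPr), C4 (ring-fusion CH), C5 (CH–O-aroyl), C6=C7(Me), C8 (C=O), C9 (CH2), C10 (quaternary C–Me). Ring A is the cyclopentane (C1–C4, C10), ring B the cycloheptenone (C4–C10), and β is the face of ring A that carries the C1 oxygen.
2. Enabling feature: on ring A the C1 oxygen is cis to the C9 methylene on the adjacent quaternary C10, and C9 is bonded to the carbonyl carbon C8. O–C8–C9–C10–C1 is therefore a latent five-membered acetal/lactone ring made only of target atoms. With C3 as a ketone, C10 is the β-carbon of an enone (C3=O, C4=C10) and C4–C5 is an aldol bond.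
3. Key disconnection: C9–C10 and C4–C5 are formed together by an O-tethered radical conjugate addition/boron-enolate aldol of the iodoacetal of (R)-4-hydroxy-3-methylcyclopent-2-enone with acrolein. This sets C10, C4 (trans to C9, the trans ring fusion) and C5.
4. After the key step: C3 ketone → enol triflate → isopropyl alkene → β-epoxide → tertiary carbinol. The acetal is oxidised to the γ-lactone, which isopropenyllithium opens (C7–C8 bond, free C1 hydroxyl, then acetate).
5. Ring order: ring A from the chiral pool; a temporary oxolane ring in the key step (opened in step 12); ring B last by ring-closing metathesis at C6=C7; then the aroyl ester and release of the phenol.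

Key step: step 5

Remark: 1 is taken as the commercial chiral-pool starting material; the acetal carbon of 6 and 8–14 is a mixture of epimers (written without a descriptor) and becomes the lactone carbonyl in step 11.

**Route**

Step 1
Reactants: 1 (4R)-4-(tert-butyldimethylsilyloxy)cyclopent-2-en-1-one
Product: 2 tert-butyldimethyl{[(1R,2R)-2-methyl-4-(trimethylsilyloxy)cyclopent-3-en-1-yl]oxy}silane (methyl trans to the silyloxy group)
Conditions: Me2CuLi (from CuI and 2 MeLi), Me3SiCl, THF, −78 °C; Et3N, aq. NaHCO3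
Reagents that add atoms: lithium dimethylcuprate, [Li+].C[Cu-]C; chlorotrimethylsilane, C[Si](C)(C)Cl
Why: Chlorosilane-accelerated conjugate addition of a Gilman cuprate is standard for 4-silyloxycyclopentenones, methyl adding anti to the silyloxy group (a centre erased in step 2) and the enolate being trapped regiospecifically as the silyl enol ether.

Step 2
Reactants: 2 tert-butyldimethyl{[(1R,2R)-2-methyl-4-(trimethylsilyloxy)cyclopent-3-en-1-yl]oxy}silane
Product: 3 (4R)-4-(tert-butyldimethylsilyloxy)-3-methylcyclopent-2-en-1-one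
Conditions: Pd(OAc)2 (1.05 equiv), MeCN, rt
Reagents that add atoms: none
Why: Saegusa–Ito oxidation of the regiodefined silyl enol ether should place the enone double bond toward the methyl-bearing carbon without touching the carbinol centre.

Step 3
Reactants: 3 (4R)-4-(tert-butyldimethylsilyloxy)-3-methylcyclopent-2-en-1-one
Product: 4 (4R)-4-hydroxy-3-methylcyclopent-2-en-1-one
Conditions: aq. HF, MeCN, 0 °C
Reagents that add atoms: none
Why: Acidic fluoride desilylation avoids the base-induced elimination and racemisation to which 4-hydroxycyclopentenones are prone.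

Step 4
Reactants: 4 (4R)-4-hydroxy-3-methylcyclopent-2-en-1-one; 5 ethyl vinyl ether
Product: 6 (4R)-4-(1-ethoxy-2-iodoethoxy)-3-methylcyclopent-2-en-1-one (both acetal epimers)
Conditions: N-iodosuccinimide, 5 (excess), CH2Cl2, −40 to 0 °C
Reagents that add atoms: N-iodosuccinimide, O=C1CCC(=O)N1I
Why: Iodoetherification of the enol ether in the presence of the alcohol is the standard entry to Ueno–Stork iodoacetals, and the electron-poor enone double bond should not compete.

Step 5
Reactants: 6 (4R)-4-(1-ethoxy-2-iodoethoxy)-3-methylcyclopent-2-en-1-one; 7 acrolein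
Product: 9 (3aS,4R,6aR)-2-ethoxy-4-[(1R)-1-hydroxyprop-2-en-1-yl]-3a-methylhexahydro-5H-cyclopenta[b]furan-5-one, via diethylboron enolate 8 (not isolated)
Conditions: Et3B (2.5 equiv), dry air (slow addition), toluene, −78 to −40 °C; argon purge; then 7 (3 equiv), −78 to −20 °C; pH 7 buffer, MeOH
Reagents that add atoms: none
Why: Proposed new method: an ethyl radical from Et3B/O2 abstracts iodine from 6, the nucleophilic primary radical (C9) adds 5-exo-trig to the enone β-carbon C10 and so closes the oxolane ring of a cis-fused 2-oxabicyclo[3.3.0]octane, the α-keto radical at C4 is captured at oxygen by Et3B to give the regiodefined diethylboron enolate 8 and a new ethyl radical, and 8 then adds to acrolein through a closed six-membered transition state to form C4–C5. The closest known reactions are the Ueno–Stork haloacetal radical cyclisation onto enones and the Et3B-mediated three-component coupling of alkyl iodides, enones and aldehydes by way of boron enolates; their union in one flask on a β-methyl cyclopentenone is what is new. The quaternary centre C10 is controlled by the tether, because the acetal oxygen on the existing C1 stereocentre can deliver C9 only to its own face (a five-five ring system closes only cis), which leaves the methyl group on the convex face. C4 is controlled by the bicycle, the aldehyde approaching the enolate on the convex face and so trans to C9 (the future trans ring fusion), and C5 by the chair Zimmerman–Traxler transition state of the ring-locked E-enolate, which should give the anti aldol that the target requires; the acetal carbon forms as a mixture that is removed in step 11. The step needs 5-exo over 6-endo closure (secured by ring size and by the polarity match of the alkyl radical with the enone β-carbon), reaction of the enolate only at C4 (secured because it is born there and not equilibrated, whereas deprotonation of the corresponding ketone would occur at C2), and 1,2-addition to acrolein (normal for boron enolates; acrolein is added only after the radical phase so that radicals do not consume it).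

Step 6
Reactants: 9 (3aS,4R,6aR)-2-ethoxy-4-[(1R)-1-hydroxyprop-2-en-1-yl]-3a-methylhexahydro-5H-cyclopenta[b]furan-5-one
Product: 10 (3aS,4R,6aR)-4-[(1R)-1-(tert-butyldimethylsilyloxy)prop-2-en-1-yl]-2-ethoxy-3a-methylhexahydro-5H-cyclopenta[b]furan-5-one
Conditions: TBSOTf, 2,6-lutidine, CH2Cl2, −78 °C
Reagents that add atoms: tert-butyldimethylsilyl trifluoromethanesulfonate, CC(C)(C)[Si](C)(C)OS(=O)(=O)C(F)(F)F
Why: Low-temperature silylation with a silyl triflate and a hindered pyridine base should protect the aldol hydroxyl without retro-aldol cleavage or β-elimination.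

Step 7
Reactants: 10 (3aS,4R,6aR)-4-[(1R)-1-(tert-butyldimethylsilyloxy)prop-2-en-1-yl]-2-ethoxy-3a-methylhexahydro-5H-cyclopenta[b]furan-5-one
Product: 11 (3aS,4R,6aR)-4-[(1R)-1-(tert-butyldimethylsilyloxy)prop-2-en-1-yl]-2-ethoxy-3a-methyl-3,3a,4,6a-tetrahydro-2H-cyclopenta[b]furan-5-yl trifluoromethanesulfonate
Conditions: KHMDS, THF, −78 °C; N-(5-chloropyridin-2-yl)triflimide, −78 °C
Reagents that add atoms: N-(5-chloropyridin-2-yl)bis(trifluoromethanesulfonyl)imide, FC(F)(F)S(=O)(=O)N(c1ccc(Cl)cn1)S(=O)(=O)C(F)(F)F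
Why: Kinetic deprotonation should occur at the unhindered C2 methylene (C4–H is tertiary and next to the quaternary carbon), and O-triflation of the enolate at −78 °C should be faster than expulsion of the β-alkoxy group on C1.

Step 8
Reactants: 11 (3aS,4R,6aR)-4-[(1R)-1-(tert-butyldimethylsilyloxy)prop-2-en-1-yl]-2-ethoxy-3a-methyl-3,3a,4,6a-tetrahydro-2H-cyclopenta[b]furan-5-yl trifluoromethanesulfonate
Product: 12 tert-butyl({(1R)-1-[2-ethoxy-3a-methyl-5-(propan-2-yl)-3,3a,4,6a-tetrahydro-2H-cyclopenta[b]furan-4-yl]prop-2-en-1-yl}oxy)dimethylsilane (ring centres as in 11)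
Conditions: i-PrMgCl, Fe(acac)3 (5 mol%), THF/NMP, −30 °C
Reagents that add atoms: isopropylmagnesium chloride, CC(C)[Mg]Cl
Why: Iron-catalysed Kumada-type coupling of enol triflates with alkyl Grignard reagents tolerates acetals and silyl ethers and should install the isopropyl group without touching any stereocentre.

Step 9
Reactants: 12 tert-butyl({(1R)-1-[2-ethoxy-3a-methyl-5-(propan-2-yl)-3,3a,4,6a-tetrahydro-2H-cyclopenta[b]furan-4-yl]prop-2-en-1-yl}oxy)dimethylsilane
Product: 13 the 5,6-epoxide of 12 with the epoxide oxygen on the face of the ring oxygen (β, trans to the C4 side chain)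
Conditions: mCPBA, NaHCO3, CH2Cl2, 0 °C
Reagents that add atoms: 3-chloroperoxybenzoic acid, OOC(=O)c1cccc(Cl)c1
Why: Prilezhaev epoxidation is chemoselective for the electron-rich trisubstituted alkene over the vinyl group, and the peracid should approach the face opposite the large C4 side chain and the angular methyl group, which places the C3–O bond β.

Step 10
Reactants: 13 the β-5,6-epoxide of 12
Product: 14 2-ethoxy-5-hydroxy-3a-methyl-5-(propan-2-yl)-4-[(1R)-1-(tert-butyldimethylsilyloxy)prop-2-en-1-yl]hexahydro-2H-cyclopenta[b]furan (5-hydroxyl cis to the ring oxygen and isopropyl cis to the C4 side chain)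
Conditions: LiEt3BH, THF, 0 to 50 °C; H2O
Reagents that add atoms: none
Why: Hydride should open the trisubstituted epoxide by SN2 attack at the secondary carbon C2, so the C3–O bond and its configuration stay untouched and the tertiary carbinol results.

Step 11
Reactants: 14 2-ethoxy-5-hydroxy-3a-methyl-5-(propan-2-yl)-4-[(1R)-1-(tert-butyldimethylsilyloxy)prop-2-en-1-yl]hexahydro-2H-cyclopenta[b]furan
Product: 15 5-hydroxy-3a-methyl-5-(propan-2-yl)-4-[(1R)-1-(tert-butyldimethylsilyloxy)prop-2-en-1-yl]hexahydro-2H-cyclopenta[b]furan-2-one (configuration as in 14)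
Conditions: Jones reagent (CrO3, H2SO4, H2O), acetone, 0 °C
Reagents that add atoms: water, O
Why: Jones oxidation (acid hydrolysis to the lactol, then chromic acid oxidation) is the usual conversion of Ueno–Stork ethyl acetals into γ-lactones, and the tertiary alcohol cannot be oxidised.

Step 12
Reactants: 15 5-hydroxy-3a-methyl-5-(propan-2-yl)-4-[(1R)-1-(tert-butyldimethylsilyloxy)prop-2-en-1-yl]hexahydro-2H-cyclopenta[b]furan-2-one; 16 2-bromopropene
Product: 18 ring A diol dienone with C1 β-hydroxyl; C3 β-hydroxyl and α-isopropyl; C4 α-[(1R)-1-(tert-butyldimethylsilyloxy)prop-2-en-1-yl]; C10 α-methyl and β-CH2C(=O)C(CH3)=CH2 (in equilibrium with its cyclic hemiketal), via isopropenyllithium 17 (not isolated)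
Conditions: 16, t-BuLi (2 equiv per 16), Et2O, −78 °C; then 15 (0.45 equiv relative to 17), THF, −78 °C; H2O at −78 °C
Reagents that add atoms: none
Why: Alkenyllithium reagents add only once to γ-lactones at −78 °C because the lithium hemiketal survives until the quench, which here forms the C7–C8 bond and frees the C1 hydroxyl, one further equivalent being consumed by the tertiary hydroxyl.

Step 13
Reactants: 18 ring A diol dienone
Product: 19 the C1 acetate of 18
Conditions: Ac2O, pyridine, DMAP (cat.), CH2Cl2, 0 °C to rt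
Reagents that add atoms: acetic anhydride, CC(=O)OC(C)=O
Why: DMAP-catalysed acetylation should discriminate the secondary C1 hydroxyl from the hindered tertiary C3 hydroxyl and draws the hemiketal equilibrium to the open keto acetate.

Step 14
Reactants: 19 the C1 acetate of 18
Product: 20 (1R,3R,3aR,4R,8aS)-4-(tert-butyldimethylsilyloxy)-3-hydroxy-6,8a-dimethyl-7-oxo-3-(propan-2-yl)-1,2,3,3a,4,7,8,8a-octahydroazulen-1-yl acetate
Conditions: second-generation Grubbs catalyst, RuCl2(=CHPh)(PCy3)(H2IMes) (5 mol%), CH2Cl2 (high dilution), 40 °C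
Reagents that add atoms: none
Why: Ring-closing metathesis between the vinyl group and the isopropenyl ketone should close ring B as the trisubstituted enone, the two chains being trans on ring A so that the trans ring fusion set in step 5 is kept.

Step 15
Reactants: 20 (1R,3R,3aR,4R,8aS)-4-(tert-butyldimethylsilyloxy)-3-hydroxy-6,8a-dimethyl-7-oxo-3-(propan-2-yl)-1,2,3,3a,4,7,8,8a-octahydroazulen-1-yl acetate
Product: 21 (1R,3R,3aR,4R,8aS)-3,4-dihydroxy-6,8a-dimethyl-7-oxo-3-(propan-2-yl)-1,2,3,3a,4,7,8,8a-octahydroazulen-1-yl acetate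
Conditions: HF·pyridine, pyridine, THF, 0 °C to rt
Reagents that add atoms: none
Why: Buffered HF·pyridine cleaves the secondary silyl ether under non-basic conditions that the γ-oxygenated enone and the acetate should tolerate.

Step 16
Reactants: 21 (1R,3R,3aR,4R,8aS)-3,4-dihydroxy-6,8a-dimethyl-7-oxo-3-(propan-2-yl)-1,2,3,3a,4,7,8,8a-octahydroazulen-1-yl acetate; 22 4-acetoxybenzoyl chloride
Product: 23 (1R,3R,3aR,4R,8aS)-1-acetoxy-3-hydroxy-6,8a-dimethyl-7-oxo-3-(propan-2-yl)-1,2,3,3a,4,7,8,8a-octahydroazulen-4-yl 4-acetoxybenzoate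
Conditions: 22, pyridine, DMAP (cat.), CH2Cl2, 0 °C to rt
Reagents that add atoms: none
Why: DMAP-catalysed acylation of the secondary allylic alcohol with the acid chloride proceeds with retention at C5, and the tertiary hydroxyl is too hindered to react.

Step 17
Reactants: 23 (1R,3R,3aR,4R,8aS)-1-acetoxy-3-hydroxy-6,8a-dimethyl-7-oxo-3-(propan-2-yl)-1,2,3,3a,4,7,8,8a-octahydroazulen-4-yl 4-acetoxybenzoate
Product: 24 (1R,3R,3aR,4R,8aS)-1-acetoxy-3-hydroxy-6,8a-dimethyl-7-oxo-3-(propan-2-yl)-1,2,3,3a,4,7,8,8a-octahydroazulen-4-yl 4-hydroxybenzoate (target)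
Conditions: NH4OAc, MeOH/H2O, rt
Reagents that add atoms: none
Why: Aryl acetates undergo methanolysis with ammonium acetate much faster than alkyl acetates or benzoates because phenoxide is the better leaving group, so the phenol should be released chemoselectively.

**Compound list**

1 | (4R)-4-(tert-butyldimethylsilyloxy)cyclopent-2-en-1-one | CC(C)(C)[Si](C)(C)O[C@@H]1CC(=O)C=C1 | starting material
2 | tert-butyldimethyl{[(1R,2R)-2-methyl-4-(trimethylsilyloxy)cyclopent-3-en-1-yl]oxy}silane | CC(C)(C)[Si](C)(C)O[C@@H]1CC(O[Si](C)(C)C)=C[C@H]1C | intermediate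
3 | (4R)-4-(tert-butyldimethylsilyloxy)-3-methylcyclopent-2-en-1-one | CC(C)(C)[Si](C)(C)O[C@@H]1CC(=O)C=C1C | intermediate
4 | (4R)-4-hydroxy-3-methylcyclopent-2-en-1-one | O[C@@H]1CC(=O)C=C1C | intermediate
5 | ethyl vinyl ether | CCOC=C | starting material
6 | (4R)-4-(1-ethoxy-2-iodoethoxy)-3-methylcyclopent-2-en-1-one (acetal epimers) | CCOC(CI)O[C@@H]1CC(=O)C=C1C | intermediate
7 | acrolein | C=CC=O | starting material
8 | diethyl{[(3aS,6aR)-2-ethoxy-3a-methyl-3,3a,6,6a-tetrahydro-2H-cyclopenta[b]furan-5-yl]oxy}borane (cis-fused boron enolate) | CCOC3O[C@@H]1CC(OB(CC)CC)=C[C@]1(C)C3 | intermediate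
9 | (3aS,4R,6aR)-2-ethoxy-4-[(1R)-1-hydroxyprop-2-en-1-yl]-3a-methylhexahydro-5H-cyclopenta[b]furan-5-one (cis-fused; side chain trans to the C3 methylene) | CCOC3O[C@@H]1CC(=O)[C@@H]([C@H](O)C=C)[C@]1(C)C3 | intermediate
10 | (3aS,4R,6aR)-4-[(1R)-1-(tert-butyldimethylsilyloxy)prop-2-en-1-yl]-2-ethoxy-3a-methylhexahydro-5H-cyclopenta[b]furan-5-one | CCOC3O[C@@H]1CC(=O)[C@@H]([C@H](O[Si](C)(C)C(C)(C)C)C=C)[C@]1(C)C3 | intermediate
11 | (3aS,4R,6aR)-4-[(1R)-1-(tert-butyldimethylsilyloxy)prop-2-en-1-yl]-2-ethoxy-3a-methyl-3,3a,4,6a-tetrahydro-2H-cyclopenta[b]furan-5-yl trifluoromethanesulfonate | CCOC3O[C@@H]1C=C(OS(=O)(=O)C(F)(F)F)[C@@H]([C@H](O[Si](C)(C)C(C)(C)C)C=C)[C@]1(C)C3 | intermediate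
12 | tert-butyl({(1R)-1-[2-ethoxy-3a-methyl-5-(propan-2-yl)-3,3a,4,6a-tetrahydro-2H-cyclopenta[b]furan-4-yl]prop-2-en-1-yl}oxy)dimethylsilane (ring centres as in 11) | CCOC3O[C@@H]1C=C(C(C)C)[C@@H]([C@H](O[Si](C)(C)C(C)(C)C)C=C)[C@]1(C)C3 | intermediate
13 | 5,6-epoxide of 12, oxygen on the face of the ring oxygen | CCOC3O[C@@H]1[C@@H]4O[C@]4(C(C)C)[C@@H]([C@H](O[Si](C)(C)C(C)(C)C)C=C)[C@]1(C)C3 | intermediate
14 | 2-ethoxy-5-hydroxy-3a-methyl-5-(propan-2-yl)-4-[(1R)-1-(tert-butyldimethylsilyloxy)prop-2-en-1-yl]hexahydro-2H-cyclopenta[b]furan (5-hydroxyl cis to the ring oxygen) | CCOC3O[C@@H]1C[C@@](O)(C(C)C)[C@@H]([C@H](O[Si](C)(C)C(C)(C)C)C=C)[C@]1(C)C3 | intermediate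
15 | 5-hydroxy-3a-methyl-5-(propan-2-yl)-4-[(1R)-1-(tert-butyldimethylsilyloxy)prop-2-en-1-yl]hexahydro-2H-cyclopenta[b]furan-2-one | O=C3O[C@@H]1C[C@@](O)(C(C)C)[C@@H]([C@H](O[Si](C)(C)C(C)(C)C)C=C)[C@]1(C)C3 | intermediate
16 | 2-bromopropene | CC(Br)=C | starting material
17 | isopropenyllithium | [Li]C(C)=C | intermediate
18 | ring A diol dienone (C1 β-OH; C3 β-OH and α-iPr; C4 α-[(1R)-1-(tert-butyldimethylsilyloxy)prop-2-en-1-yl]; C10 α-Me and β-CH2C(=O)C(CH3)=CH2) | O[C@@H]1C[C@@](O)(C(C)C)[C@@H]([C@H](O[Si](C)(C)C(C)(C)C)C=C)[C@]1(C)CC(=O)C(C)=C | intermediate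
19 | C1 acetate of 18 | CC(=O)O[C@@H]1C[C@@](O)(C(C)C)[C@@H]([C@H](O[Si](C)(C)C(C)(C)C)C=C)[C@]1(C)CC(=O)C(C)=C | intermediate
20 | (1R,3R,3aR,4R,8aS)-4-(tert-butyldimethylsilyloxy)-3-hydroxy-6,8a-dimethyl-7-oxo-3-(propan-2-yl)-1,2,3,3a,4,7,8,8a-octahydroazulen-1-yl acetate | CC(=O)O[C@@H]1C[C@@](O)(C(C)C)[C@H]2[C@H](O[Si](C)(C)C(C)(C)C)C=C(C)C(=O)C[C@]12C | intermediate
21 | (1R,3R,3aR,4R,8aS)-3,4-dihydroxy-6,8a-dimethyl-7-oxo-3-(propan-2-yl)-1,2,3,3a,4,7,8,8a-octahydroazulen-1-yl acetate | CC(=O)O[C@@H]1C[C@@](O)(C(C)C)[C@H]2[C@H](O)C=C(C)C(=O)C[C@]12C | intermediate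
22 | 4-acetoxybenzoyl chloride | CC(=O)Oc1ccc(cc1)C(Cl)=O | starting material
23 | (1R,3R,3aR,4R,8aS)-1-acetoxy-3-hydroxy-6,8a-dimethyl-7-oxo-3-(propan-2-yl)-1,2,3,3a,4,7,8,8a-octahydroazulen-4-yl 4-acetoxybenzoate | CC(=O)O[C@@H]1C[C@@](O)(C(C)C)[C@H]2[C@H](OC(=O)c3ccc(OC(C)=O)cc3)C=C(C)C(=O)C[C@]12C | intermediate
24 | (1R,3R,3aR,4R,8aS)-1-acetoxy-3-hydroxy-6,8a-dimethyl-7-oxo-3-(propan-2-yl)-1,2,3,3a,4,7,8,8a-octahydroazulen-4-yl 4-hydroxybenzoate | CC(=O)O[C@@H]1C[C@@](O)(C(C)C)[C@H]2[C@H](OC(=O)c3ccc(O)cc3)C=C(C)C(=O)C[C@]12C | target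

Total step count: 17. Longest linear sequence: 17 steps (from 1).

**Steps most likely to fail**

Step 5 (carries the label). What may go wrong: loss of the boron enolate before the aldol (protonation or breakdown of the iodine-transfer chain), or erosion of the convex-face and anti selectivity in the aldol. Fallback with known reactions, in two operations, setting out from 6. A nickel-catalysed reductive conjugate addition of the alkyl iodide to the enone in the presence of a chlorosilane (NiCl2(dme), neocuproine, manganese powder, Me3SiCl, DMF, rt) should effect the same tether-controlled ring closure and trap the enolate as the trimethylsilyl enol ether F1. Cleavage of F1 with MeLi (THF, 0 °C) should give the regiodefined lithium enolate F2, which is added to acrolein 7 at −78 °C (closed transition state, convex face). The sequence comes back to the route at 9.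

Step 7. What may go wrong: expulsion of the β-alkoxy group on C1 from the C2 enolate (opening of the oxolane ring), or incomplete regiocontrol in the deprotonation. Fallback without an enolate, setting out from 10. Condensation with hydrazine hydrate (EtOH, Et3N) should give the hydrazone F3. Barton vinyl iodide synthesis (I2, tetramethylguanidine, THF) should then give the vinyl iodide F4 on the less hindered C2 side. Negishi coupling of F4 with i-PrZnBr (Pd(OAc)2, CPhos, THF) comes back to the route at 12.

Step 9. What may go wrong: poor facial selectivity of the epoxidation (attack on the face of the C4 side chain), which would give the C3 epimer after step 10. Fallback by hydroxyl-directed epoxidation, setting out from 12. Mild hydrolysis of the acetal (AcOH, THF, H2O) should give the lactol F5, and NaBH4 (MeOH) the diol F6 with a free allylic C1 hydroxyl. VO(acac)2 with t-BuOOH should then deliver the epoxide oxygen syn to that hydroxyl to give the epoxy diol F7. LiAlH4 opens F7 at C2 to the triol F8. Oxidative lactonisation of the primary alcohol of F8 (TEMPO, PhI(OAc)2, CH2Cl2) comes back to the route at 15.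

Further compounds
F1 | step 5 | {[(3aS,6aR)-2-ethoxy-3a-methyl-3,3a,6,6a-tetrahydro-2H-cyclopenta[b]furan-5-yl]oxy}trimethylsilane | CCOC3O[C@@H]1CC(O[Si](C)(C)C)=C[C@]1(C)C3
F2 | step 5 | lithium (3aS,6aR)-2-ethoxy-3a-methyl-3,3a,6,6a-tetrahydro-2H-cyclopenta[b]furan-5-olate | CCOC3O[C@@H]1CC(O[Li])=C[C@]1(C)C3
F3 | step 7 | hydrazone of 10 | CCOC3O[C@@H]1CC(=NN)[C@@H]([C@H](O[Si](C)(C)C(C)(C)C)C=C)[C@]1(C)C3
F4 | step 7 | 5-iodo analogue of 11 (vinyl iodide) | CCOC3O[C@@H]1C=C(I)[C@@H]([C@H](O[Si](C)(C)C(C)(C)C)C=C)[C@]1(C)C3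
F5 | step 9 | lactol from 12 (2-hydroxy in place of 2-ethoxy) | OC3O[C@@H]1C=C(C(C)C)[C@@H]([C@H](O[Si](C)(C)C(C)(C)C)C=C)[C@]1(C)C3
F6 | step 9 | cyclopentenol diol (free C1 hydroxyl and C10 2-hydroxyethyl group) | O[C@@H]1C=C(C(C)C)[C@@H]([C@H](O[Si](C)(C)C(C)(C)C)C=C)[C@]1(C)CCO
F7 | step 9 | epoxy diol, epoxide syn to the C1 hydroxyl | O[C@@H]1[C@@H]4O[C@]4(C(C)C)[C@@H]([C@H](O[Si](C)(C)C(C)(C)C)C=C)[C@]1(C)CCO
F8 | step 9 | triol (C1 and C3 hydroxyls cis; primary alcohol on the C10 side chain) | O[C@@H]1C[C@@](O)(C(C)C)[C@@H]([C@H](O[Si](C)(C)C(C)(C)C)C=C)[C@]1(C)CCO
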